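The numbers in the tables stem from a simulated flask on assumed constants; scatter was added.

Each step in which one substrate and one reagent go to one target leaves their difference unchanged, so you can follow a flask by that difference and a count of turnovers.

| flask | substrate | reagent in the second phase | remark | time | volume of the second phase over the first |
|---|---|---|---|---|---|
| noon | 10 mM | 8.7 mM | run made earlier |  |  |
| autumn | 10 mM | 20 mM | run made earlier |  |  |
| summer | 20 mM | 13 mM | run made earlier |  |  |
| flask | 10 mM | 13.0 mM |  | 10 d | 0.25 |

| run | time / d | target / % | crystals / % |
|---|---|---|---|
| noon | 0.625 | 10 | 0 |
| noon | 1.67 | 34 | 0 |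
| noon | 3.00 | 50 | 7 |
| noon | 8.00 | 66 | 27 |
| autumn | 2.08 | 66 | 26 |
| autumn | 4.00 | 85 | 45 |
| autumn | 6.00 | 94 | 56 |
| autumn | 8.00 | 94 | 58 |
| summer | 1.04 | 26 | 7 |
| summer | 3.00 | 51 | 31 |
| summer | 5.00 | 57 | 38 |
| summer | 8.00 | 58 | 39 |

(each reading ± 1.5 percentage points)

- target and crystals together at 10 d, in percent of the substrate charged
- concentration of target in solution at 10 d, in percent of saturation

- target is meant together with its crystals
- in the second phase: reagent in the second phase; everything else is in the first
- charges count per volume of the first phase; a concentration in a rate is the amount of a species over the volume of its own phase; every rate counts per litre of the first phase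
- solid, in amounts per volume of the solution: crystals
- the earlier runs hold the two phases in the same ratio of volumes as the flask asked about

The summer run stood still at 11.6 mM of target from 13 mM of reagent, and that yield is the reagent budget b. This flask has the same reagent charge, so as an assumption of my own I carry over the same b, which gives a provisional surplus Δ = 1.60 mM over its substrate charge. Scaled to 17.8 mM for the autumn run, the second-order law, where the ratio S/R of substrate to reagent falls as exp(−kΔt), gives k = 0.0398 /mM/d from the reading at 4.00 d.

This flask therefore counts N = k·c·t = 3.98 turnovers, with c its substrate charge and t its time. With no surplus, substrate falls as one over one plus N, giving 79.9%. With reagent held at b, the pseudo-first-order extreme, it gives 99.0%. The surplus is small, so reagent falls nearly with substrate, and the exact law gives my 0.456 for the final S/R and 86.6%. Summer's dissolved target reads 3.80 mM, below that yield, so I expect crystals and 100% of saturation.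

The forecast says 82% and 103%, on the ground that “the reaction is reversible”.

The flask gives 88.7% and 100%.

    reagent in the reaction phase → decomposed reagent (k = 0.00210 /h)
    reagent in the reaction phase ⇌ reagent in the second phase, rate k2*([reagent in the reaction phase] - [reagent in the second phase]/K2) per volume of the first phase (partition coefficient = 1.20, kL = 0.0230 /h)
    crystals ⇌ target, rate k3*(cs3 - [target]) while solid is left; crystals form when [target] > cs3 (solubility = 3.90 mM, k = 4.70 /h)
    substrate ⇌ dormant form (K = 1.60, k = 0.110 /h)
    substrate + reagent in the reaction phase → target (k = 7.20 /M/h)

At 0.397 d the forward step to dormant form has a substrate half-life of 0.26 d, shorter than the 0.81 d toward target. At 10.0 d this flask holds 7.18% dormant form beside 4.17% substrate, and its 1.76 mM of decomposed reagent leaves 11.2 mM, less than the b I assumed. A neighbour flask charged with 25 mM of substrate has b worth 46.4% of its charge, and it gives 49.9%.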